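**Retrosynthetic overview** (labdane numbering throughout; the target is 6α-angeloyloxysclareol)
1. The angelate is put on last, on the only secondary hydroxyl of (13R)-labd-14-ene-6α,8α,13-triol; the 6α,8α-diol comes from a labd-7-en-6-one (epoxidation, SmI2, dissolving metal), and that enone from a labda-7,14-diene by allylic oxidation.
2. The C9–C11 bond is made by adding the C11–C16 chain (C13 taken from (R)-linalool) as an organocerium to the C9 ketone of a bicyclic enone; oxidative transposition and Birch reduction then set H-9α and remove the sulfone.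
3. Structural feature: the gem-dimethyl carbon C4 is bonded to the ring-fusion carbon C5, so ring A is opened at C3–C4 to an isopropenyl group on C5 (C4 with C18 and C19, one hydrogen short) and a 2-sulfonylallyl arm (C1–C3) on C10.
4. (R)-Carvone is ring B: it supplies C5 with that isopropenyl group, the C17 methyl on C8, the C7=C8 alkene, the C9 carbonyl and the α'-carbon that becomes C10.
5. Ring order: ring B (carvone) first, ring A second by hydrogen-atom-transfer radical closure, side chain and ring B oxygenation afterwards.

Key step: step 5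

Assumption: the configurations at the sulfone-bearing C2 (formed in the key step), at the C9 carbinol of the organocerium adduct and at the methylated carbon of 6-methylcarvone are of no consequence, because these centres are later planarised or lose the heteroatom; the expected major isomers are drawn.

**Step 1**
Reactants: 1 phenyl vinyl sulfone
Product: 2 2-(phenylsulfonyl)prop-2-en-1-ol
Conditions: aq. HCHO (37%), DABCO (1 equiv), 1,4-dioxane/H2O, rt
Reagents that add atoms: formaldehyde, C=O
Why: Morita–Baylis–Hillman hydroxymethylation, in which DABCO adds to the vinyl sulfone, the α-sulfonyl carbanion adds to formaldehyde and loss of the amine restores the alkene; no stereocentre is formed.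

**Step 2**
Reactants: 2 2-(phenylsulfonyl)prop-2-en-1-ol
Product: 3 3-bromo-2-(phenylsulfonyl)prop-1-ene
Conditions: PBr3, Et2O, 0 °C
Reagents that add atoms: phosphorus tribromide, BrP(Br)Br
Why: Conversion of a primary allylic alcohol into the bromide through its phosphite ester, where direct and allylic displacement give the same constitution; no stereocentre is formed.

**Step 3**
Reactants: 4 (R)-carvone
Product: 6 trans-6-methylcarvone, via lithium dienolate of carvone 5 (not isolated)
Conditions: LiN(iPr)2, THF, −78 °C; then MeI, −78 → 0 °C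
Reagents that add atoms: iodomethane, CI
Why: Kinetic α'-deprotonation of the enone followed by SN2 methylation of the enolate (enolate alkylation), the methyl group entering mainly trans to the isopropenyl group at a centre that is planarised again in step 4.

**Step 4**
Reactants: 6 trans-6-methylcarvone; 3 3-bromo-2-(phenylsulfonyl)prop-1-ene
Product: 8 6-methyl-6-[2-(phenylsulfonyl)allyl]carvone, via lithium enolate of 6-methylcarvone 7 (not isolated)
Conditions: LiN(iPr)2, THF, −78 → 0 °C; then 3, DMPU, −78 °C → rt
Reagents that add atoms: none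
Why: Alkylation of the tetrasubstituted lithium enolate by the activated allylic bromide (SN2 and SN2' give the same product), the electrophile approaching the face opposite the neighbouring isopropenyl group as in allylations of 6-methylcarvone, which sets quaternary C10 with the methyl cis and the sulfonylallyl arm trans to C4.

**Step 5**
Reactants: 8 6-methyl-6-[2-(phenylsulfonyl)allyl]carvone
Product: 9 trans-fused bicyclic enone with C4 gem-dimethyl and 2α-phenylsulfonyl group
Conditions: Fe(acac)3 (0.3 equiv), PhSiH3 (2.5 equiv), EtOH/HOCH2CH2OH 5:1, 0.02 M, degassed, 60 °C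
Reagents that add atoms: none
Why: The iron hydride formed from Fe(acac)3 and PhSiH3 transfers a hydrogen atom to the terminal CH2 of the electron-rich 1,1-disubstituted isopropenyl group, giving the tertiary C4 radical that already carries both methyl groups. This nucleophilic radical adds to the unsubstituted terminus C3 of the electron-poor vinyl sulfone, and the α-sulfonyl radical at C2 is reduced by divalent iron and protonated by ethanol; the closest known reaction type is the iron-hydride reductive olefin coupling (HAT-initiated Giese reaction), including ring closures that create quaternary carbons. Ring A closes in the 6-endo-trig mode, favoured over 5-exo because attack at C2 would meet a fully substituted carbon and give an unstabilised primary radical. The trans ring fusion is not created here but fixed by C5 and C10 of 8, whose two reacting arms are trans-diequatorial on ring B with the C10 methyl axial; the only new stereocentre is C2, where the sulfonyl group should end equatorial because an axial one would be 1,3-diaxial to the C10 and C4 methyls, and it is removed in step 12. The step needs site selectivity in the hydrogen atom transfer (isopropenyl over vinyl sulfone and enone) and regioselectivity in the radical addition; the first should follow from the higher reactivity of the unactivated 1,1-disubstituted alkene toward the iron hydride and the second from the polarisation of the vinyl sulfone toward C3.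

**Step 6**
Reactants: 10 (R)-linalool
Product: 11 (R)-linalool tert-butyldimethylsilyl ether
Conditions: TBSOTf, 2,6-lutidine, CH2Cl2, 0 °C → rt
Reagents that add atoms: tert-butyldimethylsilyl triflate, CC(C)(C)[Si](C)(C)OS(=O)(=O)C(F)(F)F
Why: Silylation of a hindered tertiary alcohol with the silyl triflate, which leaves the C13 configuration untouched.

**Step 7**
Reactants: 11 (R)-linalool tert-butyldimethylsilyl ether
Product: 12 (4R)-4-(tert-butyldimethylsilyloxy)-4-methylhex-5-enal
Conditions: O3 (1 equiv, Sudan Red 7B end point), CH2Cl2/MeOH, −78 °C; then Me2S, −78 °C → rt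
Reagents that add atoms: ozone, [O-][O+]=O
Why: Chemoselective ozonolysis, the electron-rich trisubstituted alkene reacting much faster than the monosubstituted vinyl group beside the quaternary carbinol carbon, with reductive work-up to the aldehyde.

**Step 8**
Reactants: 12 (4R)-4-(tert-butyldimethylsilyloxy)-4-methylhex-5-enal
Product: 13 (4R)-4-(tert-butyldimethylsilyloxy)-4-methylhex-5-enoic acid
Conditions: NaClO2, NaH2PO4, 2-methylbut-2-ene, t-BuOH/H2O, rt
Reagents that add atoms: sodium chlorite, [Na+].[O-]Cl=O
Why: Pinnick oxidation, selective for the aldehyde, with the alkene scavenger protecting the vinyl group from hypochlorous acid.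

**Step 9**
Reactants: 13 (4R)-4-(tert-butyldimethylsilyloxy)-4-methylhex-5-enoic acid
Product: 15 tert-butyl{[(3R)-5-iodo-3-methylpent-1-en-3-yl]oxy}dimethylsilane, via Barton thiohydroxamate ester 14 (not isolated)
Conditions: 1-hydroxypyridine-2(1H)-thione, DCC, DMAP (cat.), CH2Cl2, 0 °C → rt, dark; then CHI3, hν (tungsten lamp), rt
Reagents that add atoms: iodoform, IC(I)I
Why: Barton decarboxylative iodination, a radical chain in which the primary radical left after loss of CO2 takes iodine from iodoform faster than it could close a four-membered ring onto the vinyl group; C13 is not involved.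

**Step 10**
Reactants: 15 tert-butyl{[(3R)-5-iodo-3-methylpent-1-en-3-yl]oxy}dimethylsilane; 9 trans-fused bicyclic enone
Product: 18 (13R)-13-(tert-butyldimethylsilyloxy)-2α-(phenylsulfonyl)labda-7,14-dien-9-ol, via alkyllithium 16 (not isolated), via dichloro(alkyl)cerium 17 (not isolated)
Conditions: 15 (2 equiv), t-BuLi (2 equiv per iodide), Et2O/pentane, −78 °C; anhydrous CeCl3, THF, −78 °C; then 9, −78 → −40 °C; aq. NH4Cl
Reagents that add atoms: none
Why: Lithium–iodine exchange and transmetalation to the weakly basic organocerium (Imamoto reagent), which adds 1,2 to the hindered 2,6,6-trisubstituted cyclohexenone without deprotonating the sulfone, attack being expected anti to the axial C10 methyl at a carbinol centre that is planarised in step 11.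

**Step 11**
Reactants: 18 (13R)-13-(tert-butyldimethylsilyloxy)-2α-(phenylsulfonyl)labda-7,14-dien-9-ol
Product: 19 (13R)-13-(tert-butyldimethylsilyloxy)-2α-(phenylsulfonyl)labda-8,14-dien-7-one
Conditions: C5H5NH[CrO3Cl] (pyridinium chlorochromate), 4 Å molecular sieves, CH2Cl2, rt
Reagents that add atoms: pyridinium chlorochromate, [O-][Cr](=O)(=O)Cl.c1cc[nH+]cc1
Why: Babler–Dauben oxidative transposition, in which the chromate ester of the tertiary allylic alcohol shifts [3,3] to C7 and is oxidised to the enone, while the silyl ether keeps the second tertiary allylic alcohol out of the same reaction; no stereocentre is formed.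

**Step 12**
Reactants: 19 (13R)-13-(tert-butyldimethylsilyloxy)-2α-(phenylsulfonyl)labda-8,14-dien-7-one
Product: 21 (13R)-13-(tert-butyldimethylsilyloxy)labda-7,14-dien-7-yl triflate, via lithium C7 enolate 20 (not isolated)
Conditions: Li (6 equiv), NH3(l)/THF, t-BuOH (1 equiv), −78 °C; isoprene; NH3 evaporated; then PhNTf2 (excess), THF, −78 °C → rt
Reagents that add atoms: N-phenylbis(trifluoromethanesulfonimide), O=S(=O)(N(c1ccccc1)S(=O)(=O)C(F)(F)F)C(F)(F)F
Why: Dissolving-metal enone reduction with regiospecific enolate trapping, in which C9 is protonated axially from the α face (anti to the axial C10 methyl) so that the side chain becomes equatorial and β as in the labdanes, while the same reagent cleaves the C2–S bond (reductive desulfonylation) and the C7=C8 enolate is O-triflated.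

**Step 13**
Reactants: 21 (13R)-13-(tert-butyldimethylsilyloxy)labda-7,14-dien-7-yl triflate
Product: 22 (13R)-13-(tert-butyldimethylsilyloxy)labda-7,14-diene
Conditions: Pd(OAc)2 (cat.), PPh3, HCO2H, n-Bu3N, DMF, 60 °C
Reagents that add atoms: none
Why: Palladium-catalysed formate reduction of a vinyl triflate (oxidative addition to zerovalent palladium, hydride from formate, reductive elimination), which leaves the alkene at C7=C8 and creates no stereocentre.

**Step 14**
Reactants: 22 (13R)-13-(tert-butyldimethylsilyloxy)labda-7,14-diene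
Product: 23 (13R)-13-(tert-butyldimethylsilyloxy)labda-7,14-dien-6-one
Conditions: CrO3, 3,5-dimethylpyrazole, CH2Cl2, −20 °C
Reagents that add atoms: chromium trioxide, O=[Cr](=O)=O
Why: Allylic oxidation with the CrO3–3,5-dimethylpyrazole complex, which should convert the ring methylene C6 next to the alkene CH into the conjugated ketone as in α-ionone-type and drim-7-ene systems, the vinyl group having no allylic hydrogen.

**Step 15**
Reactants: 23 (13R)-13-(tert-butyldimethylsilyloxy)labda-7,14-dien-6-one
Product: 24 (13R)-13-(tert-butyldimethylsilyloxy)-7α,8α-epoxylabd-14-en-6-one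
Conditions: 30% aq. H2O2, NaOH, MeOH, 0 °C → rt
Reagents that add atoms: hydrogen peroxide, OO
Why: Weitz–Scheffer nucleophilic epoxidation of the enone, the hydroperoxide anion adding to C8 from the α face because the β face is screened by the axial C10 methyl, which sets C8 with oxygen α and methyl β.

**Step 16**
Reactants: 24 (13R)-13-(tert-butyldimethylsilyloxy)-7α,8α-epoxylabd-14-en-6-one
Product: 25 (13R)-13-(tert-butyldimethylsilyloxy)-8α-hydroxylabd-14-en-6-one
Conditions: SmI2 (2.5 equiv), THF/MeOH, −90 °C
Reagents that add atoms: none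
Why: SmI2 reduction of an α,β-epoxy ketone, in which the ketyl cleaves the C7–O bond and the samarium enolate is protonated by methanol, so the C8–O bond and its configuration are kept.

**Step 17**
Reactants: 25 (13R)-13-(tert-butyldimethylsilyloxy)-8α-hydroxylabd-14-en-6-one
Product: 26 (13R)-13-(tert-butyldimethylsilyloxy)labd-14-ene-6α,8α-diol
Conditions: Li, NH3(l)/THF, −78 °C (ketone added to the metal solution); then solid NH4Cl
Reagents that add atoms: none
Why: Dissolving-metal reduction of the ketone, which gives the thermodynamically favoured equatorial 6α-alcohol because the axial 6β-epimer would be 1,3-diaxial to the C4β and C10 methyls, and which is fast enough at −78 °C to outrun retro-aldol cleavage.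

**Step 18**
Reactants: 26 (13R)-13-(tert-butyldimethylsilyloxy)labd-14-ene-6α,8α-diol
Product: 27 (13R)-labd-14-ene-6α,8α,13-triol
Conditions: n-Bu4NF, THF, 50 °C
Reagents that add atoms: none
Why: Fluoride cleavage of the tertiary silyl ether, done before the ester is present so that no base-sensitive group is exposed; no stereocentre is affected.

**Step 19**
Reactants: 27 (13R)-labd-14-ene-6α,8α,13-triol
Product: 28 6α-angeloyloxy-(13R)-labd-14-ene-8α,13-diol (target)
Conditions: angelic acid, 2,4,6-trichlorobenzoyl chloride, Et3N, toluene, rt; then 27, 80 °C (no DMAP)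
Reagents that add atoms: angelic acid ((Z)-2-methylbut-2-enoic acid), C/C=C(/C)C(=O)O
Why: Yamaguchi-type esterification through the 2,4,6-trichlorobenzoyl mixed anhydride without a nucleophilic catalyst, which should keep the Z geometry and acylate only the secondary 6α-hydroxyl because the two tertiary alcohols are too hindered.

**Compound list**
1 | phenyl vinyl sulfone | C=CS(=O)(=O)c1ccccc1 | starting material
2 | 2-(phenylsulfonyl)prop-2-en-1-ol | C=C(CO)S(=O)(=O)c1ccccc1 | intermediate
3 | 3-bromo-2-(phenylsulfonyl)prop-1-ene | C=C(CBr)S(=O)(=O)c1ccccc1 | intermediate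
4 | (R)-carvone | O=C1C(C)=CC[C@@H](C(C)=C)C1 | starting material
5 | lithium cross-conjugated dienolate of carvone (enolate toward the α'-carbon) | [Li+].[O-]C1=C[C@H](C(C)=C)CC=C1C | intermediate (not isolated)
6 | trans-6-methylcarvone (2,6-dimethyl-5-(prop-1-en-2-yl)cyclohex-2-en-1-one, 6-methyl trans to isopropenyl; the cis epimer converges in step 4) | O=C1C(C)=CC[C@@H](C(C)=C)[C@@H]1C | intermediate
7 | lithium enolate of 6-methylcarvone (tetrasubstituted enolate) | [Li+].[O-]C1=C(C)[C@H](C(C)=C)CC=C1C | intermediate (not isolated)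
8 | 6-methyl-6-[2-(phenylsulfonyl)allyl]carvone (2,6-dimethyl-6-[2-(phenylsulfonyl)prop-2-en-1-yl]-5-(prop-1-en-2-yl)cyclohex-2-en-1-one; sulfonylallyl trans, methyl cis to isopropenyl) | O=C1C(C)=CC[C@@H](C(C)=C)[C@]1(C)CC(=C)S(=O)(=O)c2ccccc2 | intermediate
9 | trans-fused 2,5,5,8a-tetramethyl-7-(phenylsulfonyl)-4a,5,6,7,8,8a-hexahydronaphthalen-1(4H)-one (labdane numbering: C9 ketone, C7=C8, H-5α, CH3-10β, equatorial 2α-sulfone) | O=C1C(C)=CC[C@H]2C(C)(C)C[C@H](S(=O)(=O)c3ccccc3)C[C@]12C | intermediate
10 | (R)-linalool | C=C[C@](C)(O)CCC=C(C)C | starting material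
11 | (R)-linalool tert-butyldimethylsilyl ether | C=C[C@](C)(O[Si](C)(C)C(C)(C)C)CCC=C(C)C | intermediate
12 | (4R)-4-(tert-butyldimethylsilyloxy)-4-methylhex-5-enal | C=C[C@](C)(O[Si](C)(C)C(C)(C)C)CCC=O | intermediate
13 | (4R)-4-(tert-butyldimethylsilyloxy)-4-methylhex-5-enoic acid | C=C[C@](C)(O[Si](C)(C)C(C)(C)C)CCC(=O)O | intermediate
14 | Barton ester of 13 (2-thioxopyridin-1(2H)-yl ester) | C=C[C@](C)(O[Si](C)(C)C(C)(C)C)CCC(=O)On1ccccc1=S | intermediate (not isolated)
15 | tert-butyl{[(3R)-5-iodo-3-methylpent-1-en-3-yl]oxy}dimethylsilane | C=C[C@](C)(O[Si](C)(C)C(C)(C)C)CCI | intermediate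
16 | (3R)-3-(tert-butyldimethylsilyloxy)-3-methylpent-4-enyllithium | C=C[C@](C)(O[Si](C)(C)C(C)(C)C)CC[Li] | intermediate (not isolated)
17 | dichloro[(3R)-3-(tert-butyldimethylsilyloxy)-3-methylpent-4-enyl]cerium | C=C[C@](C)(O[Si](C)(C)C(C)(C)C)CC[Ce](Cl)Cl | intermediate (not isolated)
18 | (13R)-13-(tert-butyldimethylsilyloxy)-2α-(phenylsulfonyl)labda-7,14-dien-9-ol (hydroxyl β, side chain α at C9 expected) | C=C[C@](C)(O[Si](C)(C)C(C)(C)C)CC[C@]1(O)C(C)=CC[C@H]2C(C)(C)C[C@H](S(=O)(=O)c3ccccc3)C[C@]12C | intermediate
19 | (13R)-13-(tert-butyldimethylsilyloxy)-2α-(phenylsulfonyl)labda-8,14-dien-7-one | C=C[C@](C)(O[Si](C)(C)C(C)(C)C)CCC1=C(C)C(=O)C[C@H]2C(C)(C)C[C@H](S(=O)(=O)c3ccccc3)C[C@]12C | intermediate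
20 | lithium (13R)-13-(tert-butyldimethylsilyloxy)labda-7,14-dien-7-olate (H-9α, sulfone removed) | C=C[C@](C)(O[Si](C)(C)C(C)(C)C)CC[C@@H]1[C@@]2(C)CCCC(C)(C)[C@@H]2CC([O-])=C1C.[Li+] | intermediate (not isolated)
21 | (13R)-13-(tert-butyldimethylsilyloxy)labda-7,14-dien-7-yl triflate | C=C[C@](C)(O[Si](C)(C)C(C)(C)C)CC[C@@H]1[C@@]2(C)CCCC(C)(C)[C@@H]2CC(OS(=O)(=O)C(F)(F)F)=C1C | intermediate
22 | (13R)-13-(tert-butyldimethylsilyloxy)labda-7,14-diene | C=C[C@](C)(O[Si](C)(C)C(C)(C)C)CC[C@@H]1[C@@]2(C)CCCC(C)(C)[C@@H]2CC=C1C | intermediate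
23 | (13R)-13-(tert-butyldimethylsilyloxy)labda-7,14-dien-6-one | C=C[C@](C)(O[Si](C)(C)C(C)(C)C)CC[C@@H]1[C@@]2(C)CCCC(C)(C)[C@@H]2C(=O)C=C1C | intermediate
24 | (13R)-13-(tert-butyldimethylsilyloxy)-7α,8α-epoxylabd-14-en-6-one | C=C[C@](C)(O[Si](C)(C)C(C)(C)C)CC[C@@H]1[C@@]2(C)CCCC(C)(C)[C@@H]2C(=O)[C@H]3O[C@]31C | intermediate
25 | (13R)-13-(tert-butyldimethylsilyloxy)-8α-hydroxylabd-14-en-6-one | C=C[C@](C)(O[Si](C)(C)C(C)(C)C)CC[C@@H]1[C@@]2(C)CCCC(C)(C)[C@@H]2C(=O)C[C@@]1(C)O | intermediate
26 | (13R)-13-(tert-butyldimethylsilyloxy)labd-14-ene-6α,8α-diol | C=C[C@](C)(O[Si](C)(C)C(C)(C)C)CC[C@@H]1[C@@]2(C)CCCC(C)(C)[C@@H]2[C@@H](O)C[C@@]1(C)O | intermediate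
27 | (13R)-labd-14-ene-6α,8α,13-triol | C=C[C@](C)(O)CC[C@@H]1[C@@]2(C)CCCC(C)(C)[C@@H]2[C@@H](O)C[C@@]1(C)O | intermediate
28 | 6α-angeloyloxy-(13R)-labd-14-ene-8α,13-diol (CNP0203829.1) | C=C[C@](C)(O)CC[C@@H]1[C@@]2(C)CCCC(C)(C)[C@@H]2[C@@H](OC(=O)/C(C)=C\C)C[C@@]1(C)O | target

**Total step count:** 19. **Longest linear sequence:** 14 steps (from (R)-linalool: steps 6–9, then 10–19); 13 steps from (R)-carvone.

**Steps most likely to fail**

Step 5. The hydrogen atom may be delivered to the vinyl sulfone or the enone instead of the isopropenyl group, or the C4 radical may be reduced before it closes, so that reduced open-chain material or a wrongly connected ring forms. The fallback makes the same radical from a halide. It sets out from 8: dry HBr in AcOH at 0 °C adds to the isopropenyl group in the Markovnikov sense (as for carvone hydrobromide) and should give the tertiary bromide 2,6-dimethyl-5-(2-bromopropan-2-yl)-6-[2-(phenylsulfonyl)allyl]cyclohex-2-en-1-one F1. Slow addition of Bu3SnH with AIBN in benzene at 80 °C abstracts bromine, the C4 radical closes 6-endo onto the vinyl sulfone, and the stannane quenches the α-sulfonyl radical, returning to the route at 9.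

Step 14. Hydrogen abstraction may occur at C9 or C17 instead of C6, or oxidation may be incomplete, giving regioisomeric enones. The fallback builds the C6 carbonyl from the C7 ketone and does not use C–H oxidation. It sets out from 19:
- The Birch reduction of step 12 is quenched with NH4Cl instead of PhNTf2, giving (13R)-13-(tert-butyldimethylsilyloxy)labd-14-en-7-one F2.
- Kinetic deprotonation at C6 with LiN(iPr)2 at −78 °C and oxidation of the enolate with 2-(phenylsulfonyl)-3-phenyloxaziridine gives (13R)-13-(tert-butyldimethylsilyloxy)-6α-hydroxylabd-14-en-7-one F3.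
- Dess–Martin oxidation gives the 6,7-dione, which should exist as the diosphenol (13R)-13-(tert-butyldimethylsilyloxy)-7-hydroxylabda-7,14-dien-6-one F4, enolised toward C8.
- Tf2O and pyridine give the enol triflate (13R)-13-(tert-butyldimethylsilyloxy)-6-oxolabda-7,14-dien-7-yl triflate F5.
- Reduction with Pd(OAc)2, PPh3, HCO2H and n-Bu3N removes the C7 oxygen and returns to the route at 23.

Step 19. The activated angeloyl unit may isomerise from Z to E, and acylation of the hindered 6α-hydroxyl may be slow. The fallback builds the Z alkene after the ester bond is made. It sets out from 27: DCC and catalytic DMAP couple the 6α-hydroxyl with 2-[bis(2,2,2-trifluoroethoxy)phosphoryl]propanoic acid to give the 6α-O-{2-[bis(2,2,2-trifluoroethoxy)phosphoryl]propanoyl} ester of the triol F6 (epimers at the carbon next to phosphorus). Still–Gennari olefination (KN(SiMe3)2 in excess, 18-crown-6, THF, −78 °C, then acetaldehyde) should form the (Z)-2-methylbut-2-enoate in place and arrive at the target 28.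

**Further compounds**
F1 | step 5 | 2,6-dimethyl-5-(2-bromopropan-2-yl)-6-[2-(phenylsulfonyl)prop-2-en-1-yl]cyclohex-2-en-1-one (hydrobromide of 8) | O=C1C(C)=CC[C@@H](C(C)(C)Br)[C@]1(C)CC(=C)S(=O)(=O)c2ccccc2
F2 | step 14 | (13R)-13-(tert-butyldimethylsilyloxy)labd-14-en-7-one (8α-methyl epimer drawn) | C=C[C@](C)(O[Si](C)(C)C(C)(C)C)CC[C@@H]1[C@@]2(C)CCCC(C)(C)[C@@H]2CC(=O)[C@H]1C
F3 | step 14 | (13R)-13-(tert-butyldimethylsilyloxy)-6α-hydroxylabd-14-en-7-one | C=C[C@](C)(O[Si](C)(C)C(C)(C)C)CC[C@@H]1[C@@]2(C)CCCC(C)(C)[C@@H]2[C@@H](O)C(=O)[C@H]1C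
F4 | step 14 | (13R)-13-(tert-butyldimethylsilyloxy)-7-hydroxylabda-7,14-dien-6-one (diosphenol) | C=C[C@](C)(O[Si](C)(C)C(C)(C)C)CC[C@@H]1[C@@]2(C)CCCC(C)(C)[C@@H]2C(=O)C(O)=C1C
F5 | step 14 | (13R)-13-(tert-butyldimethylsilyloxy)-6-oxolabda-7,14-dien-7-yl triflate | C=C[C@](C)(O[Si](C)(C)C(C)(C)C)CC[C@@H]1[C@@]2(C)CCCC(C)(C)[C@@H]2C(=O)C(OS(=O)(=O)C(F)(F)F)=C1C
F6 | step 19 | (13R)-8α,13-dihydroxylabd-14-en-6α-yl 2-[bis(2,2,2-trifluoroethoxy)phosphoryl]propanoate | C=C[C@](C)(O)CC[C@@H]1[C@@]2(C)CCCC(C)(C)[C@@H]2[C@@H](OC(=O)C(C)P(=O)(OCC(F)(F)F)OCC(F)(F)F)C[C@@]1(C)O
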